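**Plan**

- Retrosynthesis: cut the two phenolic O–allyl bonds; trace the C4 alcohol back, through inversion of its cis epimer, to the C4 ketone; cut the O1–C2 bond of the pyran ring to a 2'-hydroxychalcone that carries a removable tert-butyl ester on C3; cut C2=C3 (Knoevenagel) to 4-(allyloxy)benzaldehyde and an aryl β-keto ester; cut the ester C–C bond, one O–allyl bond and the C8–prenyl bond (aromatic Claisen) back to 2',6'-dihydroxy-4'-methoxyacetophenone.
- Forward: rings A and B are bought; the prenyl group is placed on ring A by O-tert-prenylation and [3,3] shift; the three-carbon chain is joined by C-acylation and Knoevenagel condensation; ring C is closed last.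
- Enabling feature: the phenolic oxygen on C8a of ring A is ortho to C4a. With C4 at the ketone level and a temporary ester on C3, C2 becomes the β-carbon of an aryl enone held 1,5 to that oxygen, so O1–C2 closure repeats the chalcone → flavanone event of flavonoid biosynthesis.
- Stereochemistry: C2 (S) comes from a chiral bifunctional thiourea catalyst in the ring closure. C4 (R) comes from axial hydride delivery to the (2S)-flavanone (2,4-cis) followed by Mitsunobu inversion (2,4-trans).
- Helpers and their removal: the tert-butyl ester is lost as isobutene and CO2 in the same flask. One allyl ether blocks the second ortho oxygen so that the prenyl group ends on C8; both allyl ethers come off last without acid, because the C4 benzylic alcohol is acid-labile.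

Key step: step 6

Assumption: the quinidine-derived member of the pseudoenantiomeric pair of cinchona thioureas is taken to give the 2S series; should the sense of induction be the reverse, the quinine-derived catalyst is used and nothing else changes.

**Route**

Step 1
Reactants: 1 2',6'-dihydroxy-4'-methoxyacetophenone
Product: 2 1-{2-hydroxy-4-methoxy-6-[(2-methylbut-3-en-2-yl)oxy]phenyl}ethan-1-one
Conditions: tert-butyl (2-methylbut-3-en-2-yl) carbonate (1.05 equiv), Pd(PPh3)4 (2 mol%), THF, 0 °C → rt
Reagents that add atoms: tert-butyl (2-methylbut-3-en-2-yl) carbonate, C=CC(C)(C)OC(=O)OC(C)(C)C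
Why: Tsuji–Trost O-allylation, in which Pd(0) ionises the tertiary allylic carbonate (loss of CO2 and tert-butoxide, which deprotonates the phenol) and the phenoxide attacks the more substituted terminus of the 1,1-dimethylallyl–palladium complex under kinetic control at low temperature; the two hydroxyls of 1 are equivalent and the one left over stays locked in the C=O hydrogen bond, so one equivalent of carbonate should stop at the mono-ether.

Step 2
Reactants: 2 1-{2-hydroxy-4-methoxy-6-[(2-methylbut-3-en-2-yl)oxy]phenyl}ethan-1-one
Product: 3 1-[2,6-dihydroxy-4-methoxy-3-(3-methylbut-2-en-1-yl)phenyl]ethan-1-one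
Conditions: PhNEt2, 130 °C
Reagents that add atoms: none
Why: Aromatic Claisen rearrangement, in which the [3,3] shift can only reach the free ortho carbon (the other ortho carbon carries the acetyl group) and converts the O-bound 1,1-dimethylallyl group into the linear C-bound 3-methylbut-2-enyl group before tautomerisation restores the phenol; the basic solvent keeps the new ortho-prenylphenol from acid-induced chroman formation.

Step 3
Reactants: 3 1-[2,6-dihydroxy-4-methoxy-3-(3-methylbut-2-en-1-yl)phenyl]ethan-1-one
Product: 4 1-[2-hydroxy-4-methoxy-3-(3-methylbut-2-en-1-yl)-6-(prop-2-en-1-yloxy)phenyl]ethan-1-one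
Conditions: allyl bromide (1.05 equiv), K2CO3, acetone, rt
Reagents that add atoms: allyl bromide, C=CCBr
Why: Williamson ether synthesis, in which the hydroxyl between the prenyl and acetyl groups is the more hindered one and is held in the C=O hydrogen bond (buttressed by the prenyl group), so the mild carbonate base should alkylate the prenyl-remote hydroxyl once and stop.

Step 4
Reactants: 4 1-[2-hydroxy-4-methoxy-3-(3-methylbut-2-en-1-yl)-6-(prop-2-en-1-yloxy)phenyl]ethan-1-one
Product: 5 tert-butyl 3-[2-hydroxy-4-methoxy-3-(3-methylbut-2-en-1-yl)-6-(prop-2-en-1-yloxy)phenyl]-3-oxopropanoate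
Conditions: LiHMDS (3.2 equiv), THF, −78 °C; Boc2O (1.1 equiv), −78 → 0 °C; aq. NH4Cl
Reagents that add atoms: di-tert-butyl dicarbonate, CC(C)(C)OC(=O)OC(=O)OC(C)(C)C
Why: Claisen-type C-acylation of the phenoxide–enolate dianion of the methyl ketone with Boc2O, driven by deprotonation of the β-keto ester by the third equivalent of base; any aryl or enol tert-butyl carbonate formed first should converge on the same product by Baker–Venkataraman-type O-to-C acyl transfer, and the bulky tert-butyl ester resists lactonisation onto the free phenol.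

Step 5
Reactants: 5 tert-butyl 3-[2-hydroxy-4-methoxy-3-(3-methylbut-2-en-1-yl)-6-(prop-2-en-1-yloxy)phenyl]-3-oxopropanoate; 6 4-(prop-2-en-1-yloxy)benzaldehyde
Product: 7 tert-butyl 2-[2-hydroxy-4-methoxy-3-(3-methylbut-2-en-1-yl)-6-(prop-2-en-1-yloxy)benzoyl]-3-[4-(prop-2-en-1-yloxy)phenyl]prop-2-enoate (E/Z mixture)
Conditions: piperidine (10 mol%), AcOH (20 mol%), 4 Å MS, PhMe, rt
Reagents that add atoms: none
Why: Knoevenagel condensation of the active methylene with the aromatic aldehyde under piperidinium acetate catalysis, run at room temperature with removal of water so that base-mediated closure of the product stays slow; the E/Z mixture is carried on as such.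

Step 6
Reactants: 7 tert-butyl 2-[2-hydroxy-4-methoxy-3-(3-methylbut-2-en-1-yl)-6-(prop-2-en-1-yloxy)benzoyl]-3-[4-(prop-2-en-1-yloxy)phenyl]prop-2-enoate
Product: 9 (2S)-7-methoxy-8-(3-methylbut-2-en-1-yl)-5-(prop-2-en-1-yloxy)-2-[4-(prop-2-en-1-yloxy)phenyl]chroman-4-one, via trans-3-tert-butoxycarbonyl flavanone 8 (not isolated)
Conditions: N-[3,5-bis(trifluoromethyl)phenyl]-N'-(9-deoxy-epi-quinidin-9-yl)thiourea (10 mol%), PhMe, −25 °C; then TsOH·H2O, 80 °C
Reagents that add atoms: none
Why: The thiourea unit of the catalyst binds the two carbonyl groups of the alkylidene β-keto ester while the quinuclidine nitrogen deprotonates the ortho phenol, the phenoxide oxygen adds to the β-carbon (the future C2) and the ester-stabilised enol is protonated at C3; added TsOH then cleaves the tert-butyl ester with loss of isobutene and the β-keto acid decarboxylates through its enol, which removes the activating group. The closest known reaction type is the bifunctional-thiourea-catalysed intramolecular oxa-Michael addition of 2-hydroxyaryl alkylidene β-keto esters to 3-carboxyflavanones with acid decarboxylation in the same flask, the laboratory counterpart of the chalcone → flavanone step of flavonoid biosynthesis. The pyranone ring closes in the 6-endo-trig mode as a conjugate addition. C2 is the only stereocentre that remains and is set by the catalyst, which holds the bound enone so that one face of the β-carbon is open to the tethered phenoxide, while C3 is epimerisable and ends as CH2. The step needs regioselectivity between the two oxygens ortho to the acyl group, which the allyl ether on the prenyl-remote oxygen secures so that only the prenyl-flanked phenol can close and the prenyl group ends on C8, and it needs the catalysed path to outrun the background closure, which the low temperature and the non-polar solvent serve. Once the ring is closed no free phenol is left next to the prenyl group and both flanking oxygens are conjugated with the C4 carbonyl, so the acid should find no internal nucleophile for prenyl cyclisation, and the acidic rather than basic medium disfavours retro-oxa-Michael racemisation.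

Step 7
Reactants: 9 (2S)-7-methoxy-8-(3-methylbut-2-en-1-yl)-5-(prop-2-en-1-yloxy)-2-[4-(prop-2-en-1-yloxy)phenyl]chroman-4-one
Product: 10 (2S,4S)-7-methoxy-8-(3-methylbut-2-en-1-yl)-5-(prop-2-en-1-yloxy)-2-[4-(prop-2-en-1-yloxy)phenyl]chroman-4-ol (2,4-cis)
Conditions: NaBH4, THF/MeOH, 0 °C; chromatography on Et3N-deactivated silica
Reagents that add atoms: none
Why: Substrate-controlled hydride reduction of the chromanone, in which borohydride attacks C4 along the axial trajectory of the half-chair with the 2-aryl group equatorial and should give the equatorial alcohol, i.e. the 2,4-cis (4S) epimer; the aryl allyl ethers and the prenyl alkene are inert to NaBH4.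

Step 8
Reactants: 10 (2S,4S)-7-methoxy-8-(3-methylbut-2-en-1-yl)-5-(prop-2-en-1-yloxy)-2-[4-(prop-2-en-1-yloxy)phenyl]chroman-4-ol
Product: 11 (2S,4R)-7-methoxy-8-(3-methylbut-2-en-1-yl)-5-(prop-2-en-1-yloxy)-2-[4-(prop-2-en-1-yloxy)phenyl]chroman-4-yl 4-nitrobenzoate (2,4-trans)
Conditions: 4-O2NC6H4CO2H, PPh3, DIAD, PhMe, 0 °C → rt
Reagents that add atoms: 4-nitrobenzoic acid, OC(=O)c1ccc(cc1)[N+](=O)[O-]
Why: Mitsunobu reaction, in which the equatorial C4 oxyphosphonium ion is displaced by 4-nitrobenzoate with inversion, and in which even an ion-pair pathway at this electron-rich benzylic carbon should be captured along the same axial trajectory, so that both mechanisms lead to the 2,4-trans (4R) ester; both phenols are masked, so the acid is the only nucleophile.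

Step 9
Reactants: 11 (2S,4R)-7-methoxy-8-(3-methylbut-2-en-1-yl)-5-(prop-2-en-1-yloxy)-2-[4-(prop-2-en-1-yloxy)phenyl]chroman-4-yl 4-nitrobenzoate
Product: 12 (2S,4R)-7-methoxy-8-(3-methylbut-2-en-1-yl)-5-(prop-2-en-1-yloxy)-2-[4-(prop-2-en-1-yloxy)phenyl]chroman-4-ol (2,4-trans)
Conditions: LiOH, THF/H2O, 0 °C → rt; work-up at pH ≥ 7
Reagents that add atoms: none
Why: Saponification by acyl–oxygen cleavage, which retains the C4 configuration; the aqueous, alcohol-free and non-acidic medium is chosen so that even a competing ionisation of this labile benzylic ester could only return a C4 alcohol and never a C4 ether.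

Step 10
Reactants: 12 (2S,4R)-7-methoxy-8-(3-methylbut-2-en-1-yl)-5-(prop-2-en-1-yloxy)-2-[4-(prop-2-en-1-yloxy)phenyl]chroman-4-ol
Product: 13 (2S,4R)-2-(4-hydroxyphenyl)-7-methoxy-8-(3-methylbut-2-en-1-yl)chromane-4,5-diol (4,5,4'-trihydroxy-7-methoxy-8-prenylflavan)
Conditions: Pd(PPh3)4 (5 mol%), morpholine, THF, rt; work-up without acid, chromatography on Et3N-deactivated silica
Reagents that add atoms: none
Why: Tsuji–Trost deallylation, in which Pd(0) ionises both aryl allyl ethers and morpholine traps the allyl–palladium complexes, so that the two phenols are released under neutral to basic conditions that leave the acid-labile C4 benzylic alcohol, both stereocentres and the C-bound prenyl group untouched.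

**Compound list**

1 | 2',6'-dihydroxy-4'-methoxyacetophenone | CC(=O)c1c(O)cc(OC)cc1O | starting material
2 | 1-{2-hydroxy-4-methoxy-6-[(2-methylbut-3-en-2-yl)oxy]phenyl}ethan-1-one | CC(=O)c1c(O)cc(OC)cc1OC(C)(C)C=C | intermediate
3 | 1-[2,6-dihydroxy-4-methoxy-3-(3-methylbut-2-en-1-yl)phenyl]ethan-1-one | CC(=O)c1c(O)cc(OC)c(CC=C(C)C)c1O | intermediate
4 | 1-[2-hydroxy-4-methoxy-3-(3-methylbut-2-en-1-yl)-6-(prop-2-en-1-yloxy)phenyl]ethan-1-one | CC(=O)c1c(OCC=C)cc(OC)c(CC=C(C)C)c1O | intermediate
5 | tert-butyl 3-[2-hydroxy-4-methoxy-3-(3-methylbut-2-en-1-yl)-6-(prop-2-en-1-yloxy)phenyl]-3-oxopropanoate | CC(C)(C)OC(=O)CC(=O)c1c(OCC=C)cc(OC)c(CC=C(C)C)c1O | intermediate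
6 | 4-(prop-2-en-1-yloxy)benzaldehyde | O=Cc1ccc(OCC=C)cc1 | starting material
7 | tert-butyl 2-[2-hydroxy-4-methoxy-3-(3-methylbut-2-en-1-yl)-6-(prop-2-en-1-yloxy)benzoyl]-3-[4-(prop-2-en-1-yloxy)phenyl]prop-2-enoate (E/Z mixture) | CC(C)(C)OC(=O)C(=Cc1ccc(OCC=C)cc1)C(=O)c1c(OCC=C)cc(OC)c(CC=C(C)C)c1O | intermediate
8 | tert-butyl (2S,3R)-7-methoxy-8-(3-methylbut-2-en-1-yl)-4-oxo-5-(prop-2-en-1-yloxy)-2-[4-(prop-2-en-1-yloxy)phenyl]chromane-3-carboxylate (2,3-trans, in equilibrium with its enol) | COc1cc(OCC=C)c2c(c1CC=C(C)C)O[C@H](c1ccc(OCC=C)cc1)[C@@H](C(=O)OC(C)(C)C)C2=O | intermediate (not isolated)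
9 | (2S)-7-methoxy-8-(3-methylbut-2-en-1-yl)-5-(prop-2-en-1-yloxy)-2-[4-(prop-2-en-1-yloxy)phenyl]chroman-4-one | COc1cc(OCC=C)c2c(c1CC=C(C)C)O[C@H](c1ccc(OCC=C)cc1)CC2=O | intermediate
10 | (2S,4S)-7-methoxy-8-(3-methylbut-2-en-1-yl)-5-(prop-2-en-1-yloxy)-2-[4-(prop-2-en-1-yloxy)phenyl]chroman-4-ol (2,4-cis) | COc1cc(OCC=C)c2c(c1CC=C(C)C)O[C@H](c1ccc(OCC=C)cc1)C[C@@H]2O | intermediate
11 | (2S,4R)-7-methoxy-8-(3-methylbut-2-en-1-yl)-5-(prop-2-en-1-yloxy)-2-[4-(prop-2-en-1-yloxy)phenyl]chroman-4-yl 4-nitrobenzoate (2,4-trans) | COc1cc(OCC=C)c2c(c1CC=C(C)C)O[C@H](c1ccc(OCC=C)cc1)C[C@H]2OC(=O)c1ccc(cc1)[N+](=O)[O-] | intermediate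
12 | (2S,4R)-7-methoxy-8-(3-methylbut-2-en-1-yl)-5-(prop-2-en-1-yloxy)-2-[4-(prop-2-en-1-yloxy)phenyl]chroman-4-ol (2,4-trans) | COc1cc(OCC=C)c2c(c1CC=C(C)C)O[C@H](c1ccc(OCC=C)cc1)C[C@H]2O | intermediate
13 | (2S,4R)-2-(4-hydroxyphenyl)-7-methoxy-8-(3-methylbut-2-en-1-yl)chromane-4,5-diol | COc1cc(O)c2c(c1CC=C(C)C)O[C@H](c1ccc(O)cc1)C[C@H]2O | target

**Summary**

Total step count: 10. Longest linear sequence: 10 steps (1 → 13); aldehyde 6 is bought.

**Steps most likely to fail**

Step 6. The uncatalysed closure of the doubly ortho-substituted aroyl acrylate may compete with the catalysed one and erode the enantiomeric purity. The hot acidic decarboxylation may also protonate the prenyl alkene or open the pyranone ring. The fallback forms the C2–aryl bond instead and needs no acid at the stage of the stereocentre. It sets out from ketone 4, which is condensed with DMF dimethyl acetal (PhMe, 100 °C) to the enaminone (E)-3-(dimethylamino)-1-[2-hydroxy-4-methoxy-3-(3-methylbut-2-en-1-yl)-6-(prop-2-en-1-yloxy)phenyl]prop-2-en-1-one F1. Mild acid (AcOH, 50 °C) should close F1 to 7-methoxy-8-(3-methylbut-2-en-1-yl)-5-(prop-2-en-1-yloxy)-4H-chromen-4-one F2. A rhodium(I)/chiral diphosphine-catalysed asymmetric 1,4-addition of 4-(allyloxy)phenylboronic acid to F2, with the ligand enantiomer chosen for the 2S series, should then give flavanone 9, where the route is rejoined.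

Step 8. The activated C4 oxygen may be lost by elimination to the flav-3-ene, or collapse within an ion pair may give partial retention. The fallback replaces the bimolecular inversion by a solvolysis that uses the ease of ionisation. It sets out from cis alcohol 10, which is acetylated (Ac2O, pyridine, DMAP) to (2S,4S)-7-methoxy-8-(3-methylbut-2-en-1-yl)-5-(prop-2-en-1-yloxy)-2-[4-(prop-2-en-1-yloxy)phenyl]chroman-4-yl acetate F3. In buffered aqueous acetone (NaHCO3, rt) F3 should ionise to the 5,7-dioxygenated benzylic cation, which water should capture along the axial trajectory, the same facial preference that makes hydride give the cis alcohol, to give trans alcohol 12. The route is rejoined at 12, so step 9 is skipped, and any cis alcohol 10 that returns is recycled.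

Step 1. The π-allylpalladium complex may alkylate the phloroglucinol-type ring on carbon, be attacked at its unsubstituted terminus to give the linear ether, or etherify both hydroxyls. The fallback builds the tertiary ether without a π-allyl intermediate. It sets out from 1, which is alkylated with 3-chloro-3-methylbut-1-yne (K2CO3, KI, CuI cat., acetone, reflux) to 1-{2-hydroxy-4-methoxy-6-[(2-methylbut-3-yn-2-yl)oxy]phenyl}ethan-1-one F4. Lindlar semi-hydrogenation of F4 (H2, Pd/CaCO3–Pb, quinoline, EtOAc) should give ether 2, where the route is rejoined.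

**Further compounds**

F1 | step 6 | (E)-3-(dimethylamino)-1-[2-hydroxy-4-methoxy-3-(3-methylbut-2-en-1-yl)-6-(prop-2-en-1-yloxy)phenyl]prop-2-en-1-one | CN(C)/C=C/C(=O)c1c(OCC=C)cc(OC)c(CC=C(C)C)c1O
F2 | step 6 | 7-methoxy-8-(3-methylbut-2-en-1-yl)-5-(prop-2-en-1-yloxy)-4H-chromen-4-one | COc1cc(OCC=C)c2c(c1CC=C(C)C)occc2=O
F3 | step 8 | (2S,4S)-7-methoxy-8-(3-methylbut-2-en-1-yl)-5-(prop-2-en-1-yloxy)-2-[4-(prop-2-en-1-yloxy)phenyl]chroman-4-yl acetate | COc1cc(OCC=C)c2c(c1CC=C(C)C)O[C@H](c1ccc(OCC=C)cc1)C[C@@H]2OC(C)=O
F4 | step 1 | 1-{2-hydroxy-4-methoxy-6-[(2-methylbut-3-yn-2-yl)oxy]phenyl}ethan-1-one | CC(=O)c1c(O)cc(OC)cc1OC(C)(C)C#C
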